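A common mistake with a slow flask is to expect that more electrophile will make it proportionally faster.

| setting | spring | midnight | flask |
|---|---|---|---|
| electrophile | 0.080 M | 0.32 M | 0.16 M |
| gas | 23 mM (held) | 23 mM (held) | 23 mM (held) |
| remark | run made earlier | run made earlier |  |
| time |  |  | 5.0 d |

| run | time / d | electrophile / % | product / % |
|---|---|---|---|
| spring | 0.333 | 91 | 13 |
| spring | 0.500 | 82 | 18 |
| spring | 0.833 | 68 | 30 |
| spring | 1.67 | 42 | 59 |
| spring | 2.50 | 20 | 81 |
| spring | 4.00 | 4 | 98 |
| midnight | 0.625 | 92 | 9 |
| midnight | 1.25 | 86 | 16 |
| midnight | 2.08 | 72 | 26 |
| midnight | 2.50 | 69 | 32 |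
| midnight | 3.00 | 63 | 38 |
| midnight | 4.00 | 54 | 51 |

(standard deviation of a reading: 1.5 percentage points)

* part of the electrophile that has reacted at 5.0 d
* share of the unused nucleophile that is free and not bound as protonated nucleophile, at 5.0 d

- the numbers in the tables scatter by 1.5 percentage points (one standard deviation)
- at the start none of the gas is in solution
- a reading or a percentage of product counts all its forms, free or not
- the earlier runs do not show how much of nucleophile is bound; that part of a forecast is a guess

What do the runs give? Between the readings at 0.333 d and 2.50 d, the spring run loses electrophile at 0.0262 M d⁻¹. Between 0.625 d and 4.00 d, the midnight run loses it at 0.0360 M d⁻¹.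

And the charge? It rose by a factor of 4.00, the rate by less than that, 1.37. So I read gas uptake as the rate-limiting step and call the midnight slope the supply rate.

What follows for this flask? Take the budget time, the charge divided by the supply rate: 4.44 d, which is shorter than 5.0 d.

So is it finished? No. The spring run shows a tail, with [electrophile] still at 20% of its charge at 2.50 d.

How long is this flask in that tail? Spending half of its charge at the supply rate takes 2.22 d, which leaves 2.78 d, longer than the spring run's 2.50 d. I commit to a little above 90.0% reacted. The readings do not tell how much nucleophile is bound, so the free share stays a guess.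

The forecast gives 90% (84% to 95%) and 25% (5% to 80%), on the ground that “the rate is mostly limited by gas uptake, with a chemical step in series”. The flask gives 92.7% reacted and 8.94% free.

    crystals ⇌ product, rate k1*(cs1 - [product]) while solid is left; crystals form when [product] > cs1 (solubility = 0.0890 M, k = 3.04 × 10⁻⁴ s⁻¹)
    electrophile + nucleophile → acid set free + product (k = 9.10 × 10⁻⁴ M⁻¹ s⁻¹)
    nucleophile + acid set free ⇌ protonated nucleophile, settled at all times (K = 14000 M⁻¹)
    gas ⇌ nucleophile, rate k4*(csat - [nucleophile]) (kL = 4.39 × 10⁻⁵ s⁻¹)

In this flask the half-life of nucleophile by substitution, with the other concentrations as charged, is 0.055 d, far shorter than the budget time of 4.44 d, and [nucleophile] stood at 0.00333 M at 0.500 d against the gas saturation of 23 mM. The neighbour charged with 0.40 M has a budget time of 11.1 d, of which 5.0 d covers 45.0%, and that neighbour reacted 50.7%.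

The numbers in the tables were computed with constants of no real substance; scatter was added.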